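**Strategy (prostanoid numbering).** The five-membered ring is disconnected at both single bonds flanking its cis C10=C11 alkene, C11–C12 and C9–C10. The key step exploits the 1,3-relationship of the C9 carbonyl and the C12 tertiary carbinol across C8. A (Z)-2-silylvinyllithium acts as a cis-vinylene dianion towards a keto lactone: it adds to the C12 ketone, passes silicon from C10 to O12 (Brook shift) and acylates C10 with the lactone carbonyl. The precursor is a malic-acid-derived 2-tert-butyl-1,3-dioxolan-4-one, acylated at its quaternary carbon (C8). This temporary ring relays chirality to C12, is expelled as pivalaldehyde, and leaves a C8 hydroxyl that is later eliminated to the exocyclic diene.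

Key step: step 8

Remark: the phosphonium salt 6 is taken as commercially available, and C12 is assumed to form under non-chelation (polar Felkin–Anh) control; should the opposite facial sense prevail, (S)-malic acid would be used instead.

Step 1
Reactants: 1 (R)-malic acid; 2 pivalaldehyde
Product: 3 [(2R,4R)-2-tert-butyl-5-oxo-1,3-dioxolan-4-yl]acetic acid
Conditions: TsOH·H2O (cat.), H2SO4 (cat.), pentane, reflux (Dean–Stark); recrystallisation
Reagents that add atoms: none
Why: Acid-catalysed acetalisation engages the α-hydroxy acid unit as the five-membered dioxolanone and, under thermodynamic control, places the tert-butyl group cis to the CH2CO2H arm, so the malic stereocentre fixes the new acetal centre as 2R.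

Step 2
Reactants: 3 [(2R,4R)-2-tert-butyl-5-oxo-1,3-dioxolan-4-yl]acetic acid
Product: 5 [(2R,4R)-2-tert-butyl-5-oxo-1,3-dioxolan-4-yl]acetaldehyde, via acid chloride 4 (not isolated)
Conditions: (COCl)2, DMF (cat.), CH2Cl2, 0 °C; then LiAlH(O-t-Bu)3, THF, −78 °C
Reagents that add atoms: none
Why: The acid is activated as its chloride and reduced by the hindered hydride, which should stop at the aldehyde and leave the acylal lactone untouched at −78 °C (acid chloride reduction).

Step 3
Reactants: 5 [(2R,4R)-2-tert-butyl-5-oxo-1,3-dioxolan-4-yl]acetaldehyde; 6 (4-methoxycarbonylbutyl)triphenylphosphonium bromide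
Product: 8 methyl (5Z)-7-[(2R,4R)-2-tert-butyl-5-oxo-1,3-dioxolan-4-yl]hept-5-enoate, via phosphorus ylide 7 (not isolated)
Conditions: NaN(SiMe3)2, THF, −78 °C; then 5, −78 → 0 °C
Reagents that add atoms: none
Why: The non-stabilised ylide should react with the aldehyde under kinetic control to give the Z-alkene (Wittig reaction), faster than it enolises the aldehyde or attacks the lactone.

Step 4
Reactants: 9 (Z)-non-3-en-1-ol
Product: 11 (Z)-non-3-enoic acid, via (Z)-non-3-enal 10 (not isolated)
Conditions: TEMPO (cat.), PhI(OAc)2, MeCN/H2O, 0 °C → rt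
Reagents that add atoms: water, O
Why: The nitroxyl-catalysed oxidation takes the primary alcohol through the aldehyde hydrate to the acid under near-neutral conditions, which should keep the β,γ-Z-alkene out of conjugation.

Step 5
Reactants: 8 methyl (5Z)-7-[(2R,4R)-2-tert-butyl-5-oxo-1,3-dioxolan-4-yl]hept-5-enoate; 11 (Z)-non-3-enoic acid
Product: 14 methyl (5Z)-7-[(2R,4S)-2-tert-butyl-4-[(3Z)-non-3-enoyl]-5-oxo-1,3-dioxolan-4-yl]hept-5-enoate, via (Z)-non-3-enoyl chloride 12 (not isolated), via dioxolanone lithium enolate 13 (not isolated)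
Conditions: 11, (COCl)2, DMF (cat.), CH2Cl2, 0 °C, concentrate; 8, LiN(SiMe3)2, THF, −78 °C; enolate cannulated into 12, THF, −78 °C
Reagents that add atoms: none
Why: The base should remove the most acidic hydrogen (the lactone α-H) and the enolate should be C-acylated on the face opposite the tert-butyl group (Claisen-type acylation under self-regeneration-of-stereocentre control), which sets the quaternary centre as 4S.

Step 6
Reactants: 15 (triethylsilyl)acetylene
Product: 17 1-bromo-2-(triethylsilyl)acetylene, via lithium (triethylsilyl)acetylide 16 (not isolated)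
Conditions: n-BuLi, THF, −78 °C; then Br2, −78 °C
Reagents that add atoms: bromine, BrBr
Why: The lithium acetylide is brominated at carbon by electrophilic bromine (halogenation of a metal acetylide), leaving the C–Si bond intact.

Step 7
Reactants: 17 1-bromo-2-(triethylsilyl)acetylene
Product: 18 (Z)-(2-bromovinyl)triethylsilane
Conditions: 2-nitrobenzenesulfonohydrazide, Et3N, THF/i-PrOH, rt
Reagents that add atoms: none
Why: Diimide released from the sulfonohydrazide should deliver both hydrogens to the same face of the bromoalkyne (cis-semireduction), giving the Z-bromoalkene without touching the C–Br or C–Si bonds.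

Step 8
Reactants: 14 methyl (5Z)-7-[(2R,4S)-2-tert-butyl-4-[(3Z)-non-3-enoyl]-5-oxo-1,3-dioxolan-4-yl]hept-5-enoate; 18 (Z)-(2-bromovinyl)triethylsilane
Product: 22 methyl (5Z)-7-[(1S,5R)-1-hydroxy-5-[(2Z)-oct-2-en-1-yl]-2-oxo-5-(triethylsilyloxy)cyclopent-3-en-1-yl]hept-5-enoate, via (Z)-2-(triethylsilyl)vinyllithium 19 (not isolated), via lithium alkoxide adduct 20 (not isolated), via C10 vinyllithium after silyl shift 21 (not isolated)
Conditions: 18, t-BuLi (2 equiv), Et2O, −78 °C; 14 in THF, −78 °C; then HMPA, −78 → −40 °C; AcOH, −78 °C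
Reagents that add atoms: none
Why: Proposed new method: vinyllithium 19 should add to the C12 ketone (more electrophilic than the acylal and the remote ester); alkoxide 20, once freed by HMPA, should take the cis-disposed silyl group from C10 (1,4-Brook shift from sp2 carbon to oxygen); and the new C10 vinyllithium 21 should attack the neighbouring lactone carbonyl, whose tetrahedral intermediate collapses with loss of pivalaldehyde, so that C11–C12 and C9–C10 form in one flask and the tertiary alcohol emerges silylated. The closest known reactions are anion relay through Brook rearrangement of (Z)-γ-silyl allylic alkoxides, Parham-type cyclisation of vinyllithiums onto esters, and carbonyl additions next to 2-tert-butyl-1,3-dioxolan-4-ones in self-regeneration of stereocentres. The only ring closed is the cyclopentenone, by 5-exo-trig attack of C10 on C9. C12 is set by 1,2-induction from the quaternary C8 centre (polar Felkin–Anh addition anti to the ring C–O bond, past the flat lactone carbonyl and not the allylic CH2); a minor C12 epimer would be a separable diastereomer, so enantiopurity rests on (R)-malic acid. The step needs the Z geometry of 18 (retained on bromine–lithium exchange) so that silicon reaches O12 and C10 reaches C9, and it needs addition to outrun enolisation at C13, which low temperature and the weakly basic vinyllithium should favour.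

Step 9
Reactants: 22 methyl (5Z)-7-[(1S,5R)-1-hydroxy-5-[(2Z)-oct-2-en-1-yl]-2-oxo-5-(triethylsilyloxy)cyclopent-3-en-1-yl]hept-5-enoate
Product: 23 methyl (5Z)-7-[(3S,4R)-3-hydroxy-4-[(2Z)-oct-2-en-1-yl]-2-oxo-4-(triethylsilyloxy)-6-oxabicyclo[3.1.0]hexan-3-yl]hept-5-enoate (either cis-fused epoxide epimer)
Conditions: t-BuOOH (decane), DBU, CH2Cl2, 0 °C
Reagents that add atoms: tert-butyl hydroperoxide, CC(C)(C)OO
Why: The hydroperoxide anion should add conjugately to the electron-poor ring alkene and close to the epoxy ketone (nucleophilic epoxidation), leaving the isolated Z-alkenes untouched; both epoxide epimers converge in the next step.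

Step 10
Reactants: 23 epoxy ketone (either epimer)
Product: 25 methyl (5Z)-7-[(1S,5R)-3-bromo-1-hydroxy-5-[(2Z)-oct-2-en-1-yl]-2-oxo-5-(triethylsilyloxy)cyclopent-3-en-1-yl]hept-5-enoate, via bromo silyloxy ketone 24 (not isolated)
Conditions: Me3SiBr, CH2Cl2, −78 °C; then DBU, −78 → 0 °C; aqueous citric acid work-up
Reagents that add atoms: bromotrimethylsilane, C[Si](C)(C)Br
Why: Bromide should open the silyl-activated epoxide by SN2 attack at the α-carbon (the β-carbon is neopentyl), and DBU should then remove the acidic α-hydrogen and expel the β-silyloxy group (E1cB), restoring the ring alkene with bromine at C10.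

Step 11
Reactants: 25 methyl (5Z)-7-[(1S,5R)-3-bromo-1-hydroxy-5-[(2Z)-oct-2-en-1-yl]-2-oxo-5-(triethylsilyloxy)cyclopent-3-en-1-yl]hept-5-enoate
Product: 26 methyl (5Z,7E)-7-[(2R)-4-bromo-2-[(2Z)-oct-2-en-1-yl]-5-oxo-2-(triethylsilyloxy)cyclopent-3-en-1-ylidene]hept-5-enoate
Conditions: Ph2S[OC(CF3)2Ph]2, CH2Cl2, 0 °C → rt
Reagents that add atoms: none
Why: The sulfurane should turn the tertiary α-hydroxyl into an alkoxysulfonium leaving group that departs with an allylic C7 hydrogen, the only β-hydrogen available (dehydration), giving the cross-conjugated dienone, expected mainly as the 7E isomer in which the chain avoids the carbonyl oxygen.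

Step 12
Reactants: 26 methyl (5Z,7E)-7-[(2R)-4-bromo-2-[(2Z)-oct-2-en-1-yl]-5-oxo-2-(triethylsilyloxy)cyclopent-3-en-1-ylidene]hept-5-enoate
Product: 27 methyl (5Z,7E)-7-[(2R)-4-bromo-2-hydroxy-2-[(2Z)-oct-2-en-1-yl]-5-oxocyclopent-3-en-1-ylidene]hept-5-enoate (bromovulone I)
Conditions: HF·pyridine, THF/pyridine, 0 °C
Reagents that add atoms: none
Why: Buffered fluoride should cleave the tertiary triethylsilyl ether (desilylation) under conditions that the bromodienone and the ester tolerate, leaving the C12 configuration untouched.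

**Compound list**

1 | (R)-malic acid | O[C@H](CC(O)=O)C(O)=O | starting material
2 | pivalaldehyde | CC(C)(C)C=O | starting material
3 | [(2R,4R)-2-tert-butyl-5-oxo-1,3-dioxolan-4-yl]acetic acid | OC(=O)C[C@H]1O[C@@H](C(C)(C)C)OC1=O | intermediate
4 | [(2R,4R)-2-tert-butyl-5-oxo-1,3-dioxolan-4-yl]acetyl chloride (not isolated) | ClC(=O)C[C@H]1O[C@@H](C(C)(C)C)OC1=O | intermediate
5 | [(2R,4R)-2-tert-butyl-5-oxo-1,3-dioxolan-4-yl]acetaldehyde | O=CC[C@H]1O[C@@H](C(C)(C)C)OC1=O | intermediate
6 | (4-methoxycarbonylbutyl)triphenylphosphonium bromide | COC(=O)CCCC[P+](c1ccccc1)(c1ccccc1)c1ccccc1.[Br-] | starting material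
7 | (4-methoxycarbonylbutylidene)triphenylphosphorane (not isolated) | COC(=O)CCC[CH-][P+](c1ccccc1)(c1ccccc1)c1ccccc1 | intermediate
8 | methyl (5Z)-7-[(2R,4R)-2-tert-butyl-5-oxo-1,3-dioxolan-4-yl]hept-5-enoate | COC(=O)CCC/C=C\C[C@H]1O[C@@H](C(C)(C)C)OC1=O | intermediate
9 | (Z)-non-3-en-1-ol | CCCCC/C=C\CCO | starting material
10 | (Z)-non-3-enal (not isolated) | CCCCC/C=C\CC=O | intermediate
11 | (Z)-non-3-enoic acid | CCCCC/C=C\CC(=O)O | intermediate
12 | (Z)-non-3-enoyl chloride (not isolated) | CCCCC/C=C\CC(=O)Cl | intermediate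
13 | lithium enolate of 8 (not isolated) | COC(=O)CCC/C=C\CC1=C([O-])O[C@H](C(C)(C)C)O1.[Li+] | intermediate
14 | methyl (5Z)-7-[(2R,4S)-2-tert-butyl-4-[(3Z)-non-3-enoyl]-5-oxo-1,3-dioxolan-4-yl]hept-5-enoate | COC(=O)CCC/C=C\C[C@@]1(C(=O)C/C=C\CCCCC)O[C@@H](C(C)(C)C)OC1=O | intermediate
15 | (triethylsilyl)acetylene | C#C[Si](CC)(CC)CC | starting material
16 | lithium (triethylsilyl)acetylide (not isolated) | [Li]C#C[Si](CC)(CC)CC | intermediate
17 | 1-bromo-2-(triethylsilyl)acetylene | BrC#C[Si](CC)(CC)CC | intermediate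
18 | (Z)-(2-bromovinyl)triethylsilane | Br/C=C\[Si](CC)(CC)CC | intermediate
19 | (Z)-2-(triethylsilyl)vinyllithium (not isolated) | [Li]/C=C\[Si](CC)(CC)CC | intermediate
20 | lithium alkoxide from addition of 19 to the ketone of 14, carbinol carbon R (not isolated) | COC(=O)CCC/C=C\C[C@@]1([C@]([O-])(/C=C\[Si](CC)(CC)CC)C/C=C\CCCCC)O[C@@H](C(C)(C)C)OC1=O.[Li+] | intermediate
21 | (Z)-vinyllithium formed from 20 by silyl shift to oxygen (not isolated) | COC(=O)CCC/C=C\C[C@@]1([C@](O[Si](CC)(CC)CC)(/C=C\[Li])C/C=C\CCCCC)O[C@@H](C(C)(C)C)OC1=O | intermediate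
22 | methyl (5Z)-7-[(1S,5R)-1-hydroxy-5-[(2Z)-oct-2-en-1-yl]-2-oxo-5-(triethylsilyloxy)cyclopent-3-en-1-yl]hept-5-enoate | COC(=O)CCC/C=C\C[C@@]1(O)C(=O)C=C[C@]1(O[Si](CC)(CC)CC)C/C=C\CCCCC | intermediate
23 | methyl (5Z)-7-[(3S,4R)-3-hydroxy-4-[(2Z)-oct-2-en-1-yl]-2-oxo-4-(triethylsilyloxy)-6-oxabicyclo[3.1.0]hexan-3-yl]hept-5-enoate (epoxide carbons: either cis-fused epimer) | COC(=O)CCC/C=C\C[C@@]1(O)C(=O)C2OC2[C@]1(O[Si](CC)(CC)CC)C/C=C\CCCCC | intermediate
24 | 2-bromo-3-(trimethylsilyloxy) ketone from trans opening of 23 (epimers at the two new centres; not isolated) | COC(=O)CCC/C=C\C[C@@]1(O)C(=O)C(Br)C(O[Si](C)(C)C)[C@]1(O[Si](CC)(CC)CC)C/C=C\CCCCC | intermediate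
25 | methyl (5Z)-7-[(1S,5R)-3-bromo-1-hydroxy-5-[(2Z)-oct-2-en-1-yl]-2-oxo-5-(triethylsilyloxy)cyclopent-3-en-1-yl]hept-5-enoate | COC(=O)CCC/C=C\C[C@@]1(O)C(=O)C(Br)=C[C@]1(O[Si](CC)(CC)CC)C/C=C\CCCCC | intermediate
26 | methyl (5Z,7E)-7-[(2R)-4-bromo-2-[(2Z)-oct-2-en-1-yl]-5-oxo-2-(triethylsilyloxy)cyclopent-3-en-1-ylidene]hept-5-enoate | CCCCC/C=C\C[C@@]1(O[Si](CC)(CC)CC)C=C(Br)C(=O)/C1=C/C=C\CCCC(=O)OC | intermediate
27 | bromovulone I, methyl (5Z,7E)-7-[(2R)-4-bromo-2-hydroxy-2-[(2Z)-oct-2-en-1-yl]-5-oxocyclopent-3-en-1-ylidene]hept-5-enoate | CCCCC/C=C\C[C@@]1(O)C=C(Br)C(=O)/C1=C/C=C\CCCC(=O)OC | target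

**Step count and risks**

Total step count: 12. Longest linear sequence: 9 steps (steps 1, 2, 3, 5, 8, 9, 10, 11, 12).

Steps most likely to fail:

1. Step 8 (proposed new method). The cascade may stall or divert in several ways: enolisation of the β,γ-unsaturated ketone at C13 in place of addition; attack on the acylal carbonyl before the ketone; retro-aldol cleavage of alkoxide 20 before the silyl shift; incomplete silyl migration; or poor facial selectivity at C12. The fallback sets out from 14 and uses known reactions one at a time. (Z)-2-(Tributylstannyl)vinyllithium F1, made from commercial (Z)-1,2-bis(tributylstannyl)ethene and MeLi in THF at −78 °C, is added to the ketone of 14 in the same facial sense, and the alkoxide is trapped with Et3SiOTf to give the triethylsilyl ether of the stannylvinyl carbinol F2. Iododestannylation (I2, CH2Cl2, 0 °C) gives the (Z)-vinyl iodide F3. Iodine–lithium exchange (t-BuLi, THF/Et2O/pentane, −100 °C) and Parham-type cyclisation onto the dioxolanone carbonyl, with loss of pivalaldehyde, come back to the route at 22.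

2. Step 5. The enolate may instead deprotonate the β,γ-unsaturated acid chloride (ketene formation) or the product ketone, and the Z-alkene may slip into conjugation. The fallback sets out from 8 and 9. Alcohol 9 is oxidised with Dess–Martin periodinane to aldehyde 10, which is used cold. The lithium enolate 13 adds to it in an aldol reaction anti to the tert-butyl group to give the β-hydroxy lactone F4 (carbinol epimers). Dess–Martin oxidation of F4 comes back to the route at 14.

3. Step 9. The base may trigger α-ketol rearrangement or retro-aldol cleavage of the tertiary α-hydroxy ketone, and peroxide addition at the hindered β-carbon may be slow. The fallback sets out from 22 and avoids the epoxide. Me3SiBr adds conjugately (CH2Cl2, −78 °C) to give the 3-bromo trimethylsilyl enol ether F5. NBS brominates the enol ether at the α-carbon to give the 2,3-dibromo ketone F6. DBU then removes HBr, and the sequence comes back to the route at 25, bypassing 23 and 24.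

Further compounds
F1 | step 8 | (Z)-2-(tributylstannyl)vinyllithium | [Li]/C=C\[Sn](CCCC)(CCCC)CCCC
F2 | step 8 | triethylsilyl ether of the (Z)-stannylvinyl carbinol from 14 (carbinol carbon R) | COC(=O)CCC/C=C\C[C@@]1([C@](O[Si](CC)(CC)CC)(/C=C\[Sn](CCCC)(CCCC)CCCC)C/C=C\CCCCC)O[C@@H](C(C)(C)C)OC1=O
F3 | step 8 | corresponding (Z)-vinyl iodide | COC(=O)CCC/C=C\C[C@@]1([C@](O[Si](CC)(CC)CC)(/C=C\I)C/C=C\CCCCC)O[C@@H](C(C)(C)C)OC1=O
F4 | step 5 | methyl (5Z)-7-[(2R,4S)-2-tert-butyl-4-[(3Z)-1-hydroxynon-3-en-1-yl]-5-oxo-1,3-dioxolan-4-yl]hept-5-enoate (carbinol epimers) | COC(=O)CCC/C=C\C[C@@]1(C(O)C/C=C\CCCCC)O[C@@H](C(C)(C)C)OC1=O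
F5 | step 9 | 3-bromo trimethylsilyl enol ether from conjugate addition of Me3SiBr to 22 (epimers at the bromine-bearing carbon) | COC(=O)CCC/C=C\C[C@@]1(O)C(O[Si](C)(C)C)=CC(Br)[C@]1(O[Si](CC)(CC)CC)C/C=C\CCCCC
F6 | step 9 | 2,3-dibromo ketone (epimers at the bromine-bearing carbons) | COC(=O)CCC/C=C\C[C@@]1(O)C(=O)C(Br)C(Br)[C@]1(O[Si](CC)(CC)CC)C/C=C\CCCCC
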